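**Plan**

- Retrosynthesis: the two O–benzyl bonds are cut last. Next the C2–C1′ bond between the pyranone ring and the C15 chain is cut. The remaining achiral chromone is opened at C4–C4a (Friedel–Crafts acylation) and O1–C2 (oxa-Michael addition of a phenol to a propiolate).
- Forward: ring A is bought as 2,5-dimethoxyphenol. Ring C (the 4-pyranone) is annulated onto its only free ortho position, the methyl ethers are exchanged for benzyl ethers, and the chain is then joined to the finished 5,8-bis(benzyloxy)chromone in one step.
- Enabling feature: the C2=C3–C4=O vinylogous ester of ring C. C2 is a prochiral sp2 β-carbon carrying only H and O1, so 1,4-addition of an alkyl nucleophile makes the chain bond and the only stereocentre together.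
- Stereochemistry: C2 (R) is set by catalyst control (chiral ferrocenyl diphosphine on CuBr, delivery to the Re face of C2). The end game is neutral, so the centre is not scrambled by retro-oxa-Michael ring opening.

Key step: step 7

Assumption: the (R,Sp) antipode of the ferrocenyl diphosphine is taken to direct the alkyl group to the Re face of C2 of chromone 9; if a pilot run shows the opposite sense, the mirror-image ligand is used and nothing else changes.

**Route**

Step 1
Reactants: 1 2,5-dimethoxyphenol; 2 ethyl propiolate
Product: 3 ethyl (E)-3-(2,5-dimethoxyphenoxy)prop-2-enoate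
Conditions: DABCO (10 mol%), CH2Cl2, 0 °C to rt
Reagents that add atoms: none
Why: Amine-catalysed oxa-Michael addition of the phenol to the activated alkyne should give the E β-aryloxyacrylate; the alkene geometry is not critical because it equilibrates under the acid of step 3.

Step 2
Reactants: 3 ethyl (E)-3-(2,5-dimethoxyphenoxy)prop-2-enoate
Product: 5 (E)-3-(2,5-dimethoxyphenoxy)prop-2-enoic acid, via lithium carboxylate 4 (not isolated)
Conditions: LiOH, THF/H2O, rt; then 1 M HCl to pH 2, 0 °C
Reagents that add atoms: lithium hydroxide [Li+].[OH-]
Why: Ester saponification by acyl–oxygen cleavage; the β-aryloxyacrylate is a vinylogous carbonate and should tolerate hydroxide at room temperature and brief cold acidification.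

Step 3
Reactants: 5 (E)-3-(2,5-dimethoxyphenoxy)prop-2-enoic acid
Product: 6 5,8-dimethoxy-4H-chromen-4-one
Conditions: Eaton's reagent (P4O10 in MeSO3H), 60 °C
Reagents that add atoms: none
Why: Intramolecular Friedel–Crafts acylation; the oxygen-stabilised acylium allows E to Z rotation, and the ring can only close on the single free ortho carbon (between the aryl ether oxygen and a methoxy group), which fixes the 5,8-pattern, while P4O10 removes the water that would otherwise hydrolyse the aryl vinyl ether.

Step 4
Reactants: 6 5,8-dimethoxy-4H-chromen-4-one
Product: 8 5,8-dihydroxy-4H-chromen-4-one, via bis(dibromoboryl) ether 7 (not isolated)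
Conditions: BBr3 (5 equiv), CH2Cl2, −78 °C to rt; then H2O, 0 °C
Reagents that add atoms: none
Why: Lewis-acid-mediated cleavage of aryl methyl ethers by bromide attack on the boron-complexed methyl groups; the chromone is achiral and robust, so the harsh dealkylation is done here and not on the chiral chromanone.

Step 5
Reactants: 8 5,8-dihydroxy-4H-chromen-4-one
Product: 9 5,8-bis(benzyloxy)-4H-chromen-4-one
Conditions: BnBr (2.5 equiv), K2CO3 (3 equiv), Bu4NI (cat.), DMF, 60 °C, argon
Reagents that add atoms: benzyl bromide BrCc1ccccc1
Why: Williamson etherification of both phenols; warm DMF and iodide catalysis should overcome the hydrogen bond of the 5-hydroxyl, and argon protects the hydroquinone dianion from air.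

Step 6
Reactants: 10 1-bromopentadecane
Product: 11 pentadecylmagnesium bromide (titrated ether solution, used directly)
Conditions: Mg turnings (I2-activated), Et2O, reflux
Reagents that add atoms: magnesium [Mg]
Why: Grignard formation by insertion of magnesium into the primary C–Br bond; diethyl ether is used because strongly coordinating ethers erode enantioselectivity in the copper-catalysed step.

Step 7
Reactants: 9 5,8-bis(benzyloxy)-4H-chromen-4-one; 11 pentadecylmagnesium bromide
Product: 13 (R)-5,8-bis(benzyloxy)-2-pentadecylchroman-4-one, via magnesium enolate 12 (not isolated)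
Conditions: CuBr·SMe2 (5 mol%), (R)-1-[(Sp)-2-(dicyclohexylphosphino)ferrocenyl]ethyldiphenylphosphine (Rev-JosiPhos, 6 mol%), CH2Cl2, −78 °C, slow addition of 11 (2 equiv, Et2O); then sat. aq. NH4Cl, −78 °C
Reagents that add atoms: none
Why: The Grignard reagent transmetalates to the diphosphine-bound CuBr to give a monovalent alkylcopper species that forms a π-complex with C2=C3, adds oxidatively to give a trivalent copper σ-complex at C2 and reductively eliminates the C2–C1′ bond, leaving magnesium enolate 12, which is protonated at C3 on the cold quench. The closest known reaction type is the copper-catalysed asymmetric conjugate addition of linear alkyl Grignard reagents to chromones with ferrocenyl diphosphine ligands, used here on a 5,8-dioxygenated member of the same substrate class. No ring is closed in this step. The new stereocentre C2 is set by catalyst control: the chiral ligand on copper shields one face of the flat pyranone so that the chain is delivered to the Re face of C2 (R), the substrate having no stereo element of its own. The step needs 1,4- over 1,2-addition and the catalysed over the uncatalysed pathway; the vinylogous-ester carbonyl (donation from O1 and the 5-benzyloxy oxygen) is a poor partner for direct attack, and the low temperature, CH2Cl2 as main solvent and slow addition keep free Grignard reagent low. The enolate is quenched at −78 °C so that E1cB loss of the ring phenoxide (retro-oxa-Michael), which would erase C2, cannot start.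

Step 8
Reactants: 13 (R)-5,8-bis(benzyloxy)-2-pentadecylchroman-4-one
Product: 14 (R)-5,8-dihydroxy-2-pentadecylchroman-4-one (target)
Conditions: H2 (1 atm), 10% Pd/C, EtOAc, rt; filtration under argon
Reagents that add atoms: none
Why: Catalytic hydrogenolysis of the two aryl benzyl ethers under neutral conditions; without acid or base there is no enolisation or retro-oxa-Michael pathway, so C2 should keep its configuration, the aryl ketone is expected to resist reduction in neutral EtOAc (it becomes hydrogen-bonded to the 5-OH as that group is unveiled), and the reducing atmosphere protects the hydroquinone.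

**Compound list**

1 | 2,5-dimethoxyphenol | COc1ccc(OC)c(O)c1 | starting material
2 | ethyl propiolate | CCOC(=O)C#C | starting material
3 | ethyl (E)-3-(2,5-dimethoxyphenoxy)prop-2-enoate | CCOC(=O)/C=C/Oc1cc(OC)ccc1OC | intermediate
4 | lithium (E)-3-(2,5-dimethoxyphenoxy)prop-2-enoate (not isolated) | [Li+].[O-]C(=O)/C=C/Oc1cc(OC)ccc1OC | intermediate
5 | (E)-3-(2,5-dimethoxyphenoxy)prop-2-enoic acid | OC(=O)/C=C/Oc1cc(OC)ccc1OC | intermediate
6 | 5,8-dimethoxy-4H-chromen-4-one | O=c1ccoc2c(OC)ccc(OC)c12 | intermediate
7 | 5,8-bis(dibromoboryloxy)-4H-chromen-4-one (not isolated) | O=c1ccoc2c(OB(Br)Br)ccc(OB(Br)Br)c12 | intermediate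
8 | 5,8-dihydroxy-4H-chromen-4-one | O=c1ccoc2c(O)ccc(O)c12 | intermediate
9 | 5,8-bis(benzyloxy)-4H-chromen-4-one | O=c1ccoc2c(OCc3ccccc3)ccc(OCc3ccccc3)c12 | intermediate
10 | 1-bromopentadecane | CCCCCCCCCCCCCCCBr | starting material
11 | pentadecylmagnesium bromide | CCCCCCCCCCCCCCC[Mg]Br | intermediate
12 | bromomagnesium (R)-5,8-bis(benzyloxy)-2-pentadecyl-2H-chromen-4-olate (not isolated) | CCCCCCCCCCCCCCC[C@@H]1C=C(O[Mg]Br)c2c(OCc3ccccc3)ccc(OCc3ccccc3)c2O1 | intermediate
13 | (R)-5,8-bis(benzyloxy)-2-pentadecylchroman-4-one | CCCCCCCCCCCCCCC[C@@H]1CC(=O)c2c(OCc3ccccc3)ccc(OCc3ccccc3)c2O1 | intermediate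
14 | (R)-5,8-dihydroxy-2-pentadecylchroman-4-one | CCCCCCCCCCCCCCC[C@@H]1CC(=O)c2c(O)ccc(O)c2O1 | target

**Count**

Total steps: 8. Longest linear sequence: 7 steps (steps 1 to 5, 7 and 8); the Grignard reagent of step 6 joins at step 7.

**Steps most likely to fail**

Step 7. What may go wrong: low conversion and eroded facial selectivity, because the long-chain Grignard reagent may aggregate or precipitate at −78 °C and an uncatalysed addition, activated by magnesium chelation between the C4 carbonyl and the 5-benzyloxy oxygen, may compete with the ligand-bound copper pathway. Fallback (catalyst control replaced by resolution): setting out from 9 and 11, a ligand-free addition with CuBr·SMe2 (10 mol%) in THF/Et2O at −40 °C, where the reagent stays in solution, should give the racemic bromomagnesium enolate F1, which is protonated with aqueous NH4Cl to racemic 5,8-bis(benzyloxy)-2-pentadecylchroman-4-one F2. Preparative chromatography of F2 on an amylose tris(3,5-dimethylphenylcarbamate) chiral stationary phase should separate the enantiomers; the (R)-enantiomer is 13, where the route is rejoined, and the (S)-enantiomer is set aside.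

Step 3. What may go wrong: acid-mediated cleavage of the aryl vinyl ether (C-protonation, then loss of the phenol) and sulfonation or oligomerisation of the electron-rich ring may outrun acylation at the hindered carbon between two oxygens. Fallback (pyranone built from an ortho-hydroxyacetophenone instead): setting out from 1, ortho-acetylation under Fries-type conditions (AcOH, BF3·OEt2, 90 °C; the boron chelate of the ortho-hydroxy ketone directs the acyl group next to the phenol oxygen, and any para isomer is removed as the more polar, non-chelated compound) should give 1-(2-hydroxy-3,6-dimethoxyphenyl)ethan-1-one F3. Condensation with N,N-dimethylformamide dimethyl acetal in toluene at 100 °C should give (E)-3-(dimethylamino)-1-(2-hydroxy-3,6-dimethoxyphenyl)prop-2-en-1-one F4. Treatment of F4 with concentrated HCl in CH2Cl2 should close the ring by addition of the phenol oxygen and loss of dimethylamine, returning to the route at 6.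

Step 5. What may go wrong: incomplete alkylation of the hydrogen-bonded 5-hydroxyl, aerial oxidation of the hydroquinone dianion to the quinone, and base-induced opening of the 2-unsubstituted pyranone ring. Fallback (no protecting-group exchange; methyl ethers carried to the end, skipping steps 4, 5 and 8): setting out from 6 and 11, conjugate addition under the conditions of step 7 should give, through the bromomagnesium enolate F5, (R)-5,8-dimethoxy-2-pentadecylchroman-4-one F6. Demethylation of F6 with BBr3 in CH2Cl2 from −78 °C to 0 °C should pass through the bis(dibromoboryl) ether F7 and, after cold aqueous work-up, rejoin the route at 14. The low temperature is kept because a Lewis acid on the chiral chromanone carries some risk of C2–O1 cleavage, which is why this is the fallback and not the main route.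

**Further compounds**

F1 | step 7 | racemic bromomagnesium 5,8-bis(benzyloxy)-2-pentadecyl-2H-chromen-4-olate | CCCCCCCCCCCCCCCC1C=C(O[Mg]Br)c2c(OCc3ccccc3)ccc(OCc3ccccc3)c2O1
F2 | step 7 | racemic 5,8-bis(benzyloxy)-2-pentadecylchroman-4-one | CCCCCCCCCCCCCCCC1CC(=O)c2c(OCc3ccccc3)ccc(OCc3ccccc3)c2O1
F3 | step 3 | 1-(2-hydroxy-3,6-dimethoxyphenyl)ethan-1-one | CC(=O)c1c(O)c(OC)ccc1OC
F4 | step 3 | (E)-3-(dimethylamino)-1-(2-hydroxy-3,6-dimethoxyphenyl)prop-2-en-1-one | CN(C)/C=C/C(=O)c1c(O)c(OC)ccc1OC
F5 | step 5 | bromomagnesium (R)-5,8-dimethoxy-2-pentadecyl-2H-chromen-4-olate | CCCCCCCCCCCCCCC[C@@H]1C=C(O[Mg]Br)c2c(OC)ccc(OC)c2O1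
F6 | step 5 | (R)-5,8-dimethoxy-2-pentadecylchroman-4-one | CCCCCCCCCCCCCCC[C@@H]1CC(=O)c2c(OC)ccc(OC)c2O1
F7 | step 5 | (R)-5,8-bis(dibromoboryloxy)-2-pentadecylchroman-4-one | CCCCCCCCCCCCCCC[C@@H]1CC(=O)c2c(OB(Br)Br)ccc(OB(Br)Br)c2O1
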